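A straight line through readings that end at 90.0 min is easily carried to a time that no reading reached. The quantity to carry here is the mean gain: a target reading divided by its time, as a fraction of the substrate charged per hour.

| flask | substrate | reagent in the second phase | temperature | remark | time | volume of the second phase over the first |
|---|---|---|---|---|---|---|
| south-west | 0.89 M | 1.1 M | 55 °C | run made earlier |  |  |
| west | 1.4 M | 1.1 M | 66 °C | run made earlier |  |  |
| east | 2 M | 1.1 M | 55 °C | run made earlier |  |  |
| south | 1 M | 1.4 M | 66 °C | run made earlier |  |  |
| violet | 2.0 M | 2.00 M | 60 °C |  | 5.0 h | 1.0 |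
| grey | 1.0 M | 1.10 M | 60 °C |  | 1.5 h | 1.0 |

| south-west: time / min | south-west: target / % | west: time / min | west: target / % | east: time / min | east: target / % | south: time / min | south: target / % |
|---|---|---|---|---|---|---|---|
| 8.00 | 0.1 | 8.00 | 0.2 | 8.00 | 0 | 8.00 | 1.2 |
| 15.0 | 1.6 | 25.0 | 3.8 | 25.0 | 0 | 15.0 | 1.5 |
| 25.0 | 0 | 40.0 | 4.8 | 40.0 | 1.2 | 25.0 | 2.5 |
| 50.0 | 2.3 | 60.0 | 8.1 | 60.0 | 4.4 | 50.0 | 8.5 |
| 90.0 | 7.2 | 90.0 | 11.5 | 90.0 | 6.2 | 90.0 | 14.4 |

(standard deviation of a reading: 1 percentage point)

* which one finishes higher in amount of target, in percent of the substrate charged ("neither" within 2 percentage points) (violet / grey / neither)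
* amount of target at the end, in percent of the substrate charged, violet
* amount of target at the end, in percent of the substrate charged, grey

- charges count per volume of the first phase; a concentration in a rate is the amount of a species over the volume of its own phase; every rate counts per litre of the first phase
- the earlier runs hold the two phases in the same ratio of volumes as the flask asked about
- a reading or a percentage of target counts all its forms, free or not

The last south-west reading gives a mean gain of 0.0480 h⁻¹, and each setting then acts on that figure in turn.

Substrate comes first. South-west and east differ in substrate by a factor of 2.25, yet their last readings differ by 1 percentage point, about the scatter of a reading, so this reckoning gives substrate no factor.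

Temperature comes next. West stands 1.60 times above south-west between 55 °C and 66 °C, and taken geometrically the step to 60 °C is worth 1.24.

For reagent, south stands 1.25 times above west for 1.27 times the reagent, which reads as first order in reagent within the scatter. Going from the 1.1 M of south-west to violet's 2.00 M is therefore worth 1.82, while grey holds the reagent of south-west and takes no such factor.

Time comes last. Grey stops where the readings stop, so its mean gain of 0.0594 h⁻¹ needs no assumption about the shape of the curve and gives 8.91%. Violet's mean gain is 0.108 h⁻¹, which gives 16.2% at 90.0 min. Held straight for 5.0 h, it gives 54.0%, but that time is 3.33 times the span of the readings. This reckoning therefore places violet between those two figures, and the lower one stands above grey's 8.91%.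

The forecast names violet too, at 34% with a range of 22% to 46% that lies inside this bracket, and puts grey at 9.5% (7.5% to 11.5%), noting that “The curves hint at slowing”.

The flask gives 19.5% for violet and 9.84% for grey, so violet finishes higher.

    reagent in the reaction phase ⇌ reagent in the second phase, rate k1*([reagent in the reaction phase] - [reagent in the second phase]/K1) per volume of the first phase (partition coefficient = 0.459, kL = 6.36 × 10⁻⁵ s⁻¹)
    substrate + reagent in the reaction phase → target (k = 1.16 × 10⁻⁴ M⁻¹ s⁻¹, Ea = 90.0 kJ mol⁻¹)
    target ⇌ product in the second phase, rate k3*([target] - [product in the second phase]/K3) per volume of the first phase (partition coefficient = 0.770, kL = 0.00104 s⁻¹)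
    target → decomposed product (k = 1.37 × 10⁻⁴ s⁻¹, Ea = 117 kJ mol⁻¹)
    2 reagent in the reaction phase → homo dimer (k = 2.91 × 10⁻⁴ M⁻¹ s⁻¹, Ea = 65.0 kJ mol⁻¹)
    substrate → decomposition product (k = 6.12 × 10⁻⁷ s⁻¹, Ea = 118 kJ mol⁻¹)
    (constants at 60 °C)

Grey stands 0.93 points above its reckoning. Violet's mean gain over its 5.0 h is 0.0390 h⁻¹, less than the 0.108 h⁻¹ carried from the readings. Its target stands at 19.1% after 2.50 h and at 19.5% after 5.00 h. Violet left until 8.0 h gets the same reckoning: the straight line gives 86.7%. That flask holds 13.5% of target, less than the 16.2% reckoned at 90.0 min, and 35.7% of decomposed product.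

All runs are simulated for an exercise; scatter was added.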